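Everything rests on making ring A last. Ring A is a resorcinol with C3–H between C2–OH and C4–OH, the pattern that a vinylketene carbonyl (C2–O) and a terminal silyl ynol ether (C3–H, C4–O) deliver. Heating a 2-(1,1-dimethylallyl)-4-alkylcyclobutenone with triisopropylsiloxyacetylene should form C2–C3 and C4–C5, then close C1–C2. The arene thus appears in one operation with linker, quaternary benzylic carbon and both oxygens in place. The precursor already carries the finished prenylated chromene on a three-carbon tether. Its C8 phenol is a TIPS ether instead of an acetal, so one buffered fluoride treatment ends the synthesis and the o-(1,1-dimethylallyl)phenol never meets acid.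

Key step: step 10

Assumption: (ethynyloxy)triisopropylsilane is taken as a purchasable speciality reagent; all cyclobutene intermediates are racemic, which is irrelevant because the target has no stereocentre.
Abbreviation: Chr = 2,2-dimethyl-5-(3-methylbut-2-en-1-yl)-8-(triisopropylsilyloxy)-2H-chromen-6-yl.

Step 1
Reactants: 1 4,5-dibromobenzene-1,2-diol; 2 3-chloro-3-methylbut-1-yne
Product: 3 4,5-dibromo-2-[(2-methylbut-3-yn-2-yl)oxy]phenol
Conditions: 1 (1.3 equiv), DBU, CuCl2 (1 mol%), MeCN, 0 °C, argon
Reagents that add atoms: none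
Why: Copper-catalysed O-alkylation of a phenol with a tertiary propargylic chloride is a standard entry to aryl 1,1-dimethylpropargyl ethers; because 1 is symmetric only one monoether can form, and the bulk of the first ether group together with the slight excess of 1 should hold back a second alkylation.

Step 2
Reactants: 3 4,5-dibromo-2-[(2-methylbut-3-yn-2-yl)oxy]phenol
Product: 4 5,6-dibromo-2,2-dimethyl-2H-chromen-8-ol
Conditions: o-xylene, 140 °C
Reagents that add atoms: none
Why: Aromatic propargyl Claisen rearrangement to the only free ortho carbon, followed by enolisation, 1,5-hydrogen shift and oxa-6π electrocyclisation, is the standard thermal route from such ethers to 2,2-dimethyl-2H-chromenes and places the bromines at C5 and C6 and the free hydroxyl at C8.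

Step 3
Reactants: 4 5,6-dibromo-2,2-dimethyl-2H-chromen-8-ol; 5 methyl pent-4-enoate
Product: 7 methyl 5-(5-bromo-8-hydroxy-2,2-dimethyl-2H-chromen-6-yl)pentanoate, via B-alkyl borane 6 (not isolated)
Conditions: 5, 9-BBN-H, THF, 0 °C → rt; then 4, Pd(OAc)2, SPhos, K3PO4, THF/H2O, 60 °C
Reagents that add atoms: 9-borabicyclo[3.3.1]nonane (9-BBN-H), [H]B1C2CCCC1CCC2 (boron unit kept in 6 only)
Why: Hydroboration of the terminal alkene and B-alkyl Suzuki–Miyaura coupling install the saturated chain directly; zerovalent palladium should insert into C6–Br, which has a single ortho neighbour and lies meta to the phenoxide present under the basic conditions, and not into C5–Br, which is flanked on both sides and lies para to that strongly donating oxygen, so steric and electronic bias point the same way.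

Step 4
Reactants: 7 methyl 5-(5-bromo-8-hydroxy-2,2-dimethyl-2H-chromen-6-yl)pentanoate
Product: 8 methyl 5-[5-bromo-2,2-dimethyl-8-(triisopropylsilyloxy)-2H-chromen-6-yl]pentanoate
Conditions: TIPSCl, imidazole, DMF, rt
Reagents that add atoms: chlorotriisopropylsilane (TIPSCl), CC(C)[Si](Cl)(C(C)C)C(C)C
Why: Routine silylation of a phenol; the TIPS ether is chosen because it survives organozinc, hydride, cold dilute acid and heat and falls to fluoride together with the ring A silyl ether in the last step.

Step 5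
Reactants: 8 methyl 5-[5-bromo-2,2-dimethyl-8-(triisopropylsilyloxy)-2H-chromen-6-yl]pentanoate; 9 1-bromo-3-methylbut-2-ene (prenyl bromide)
Product: 11 methyl 5-(Chr)pentanoate, via prenylzinc bromide 10 (not isolated)
Conditions: 9, Zn, LiCl, THF, 0 °C → rt; then 8, Pd(OAc)2, CPhos, THF, rt → 40 °C
Reagents that add atoms: zinc, [Zn] (kept in 10 only)
Why: Negishi coupling of an allylic zinc halide under a bulky biarylphosphine ligand is known to give the linear prenyl arene, because C–C bond formation at the unsubstituted allyl terminus avoids a quaternary carbon next to the doubly ortho-substituted arene, and it tolerates the ester and the silyl ether.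

Step 6
Reactants: 11 methyl 5-(Chr)pentanoate
Product: 13 5-(Chr)pentanoic acid, via stannyl ester 12 (not isolated)
Conditions: Me3SnOH, 1,2-dichloroethane, 70 °C; 5% aq HCl wash
Reagents that add atoms: trimethyltin hydroxide, C[Sn](C)(C)O
Why: Me3SnOH cleaves unhindered methyl esters under nearly neutral conditions through the stannyl ester, so the aryl silyl ether that aqueous hydroxide could attack is kept.

Step 7
Reactants: 14 methyl 2,2-dimethylbut-3-enoate; 15 dibromomethane
Product: 19 [(3,3-dimethylpent-4-en-1-yn-1-yl)oxy]triisopropylsilane, via dibromomethyllithium 16 (not isolated), via dibromoenolate 17 (not isolated), via lithium ynolate 18 (not isolated)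
Conditions: 15, lithium 2,2,6,6-tetramethylpiperidide (LiTMP), THF, −78 °C; 14; more LiTMP; n-BuLi, −78 °C → rt; TIPSOTf, −78 → 0 °C
Reagents that add atoms: triisopropylsilyl trifluoromethanesulfonate (TIPSOTf), CC(C)[Si](OS(=O)(=O)C(F)(F)F)(C(C)C)C(C)C; LiTMP, [Li]N1C(C)(C)CCCC1(C)C (lithium kept in 16 to 18 only)
Why: This is a Kowalski ester homologation stopped at the ynolate stage: dibromomethyllithium adds to the non-enolisable ester, the derived dibromoenolate undergoes bromine–lithium exchange and 1,2-shift of the tertiary alkyl group, and the bulky silyl triflate traps ynolate 18 on oxygen.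

Step 8
Reactants: 13 5-(Chr)pentanoic acid; 19 [(3,3-dimethylpent-4-en-1-yn-1-yl)oxy]triisopropylsilane
Product: 22 4-[3-(Chr)propyl]-2-(2-methylbut-3-en-2-yl)-3-(triisopropylsilyloxy)cyclobut-2-en-1-one (racemic), via acid chloride 20 (not isolated), via alkylketene 21 (not isolated)
Conditions: Me2C=C(Cl)NMe2, CH2Cl2, 0 °C → rt; then slow addition to 19 (2 equiv), Et3N, CH2Cl2, 40 °C
Reagents that add atoms: 1-chloro-N,N,2-trimethylprop-1-en-1-amine, CC(C)=C(Cl)N(C)C (chlorine kept in 20 only)
Why: The chloroenamine makes the acid chloride without free HCl, Et3N dehydrochlorinates it to the alkylketene, and a ketene–ynol ether [2+2] cycloaddition follows in which the nucleophilic alkyne carbon (the one bearing the tertiary alkyl group) bonds to the ketene carbonyl carbon, so the silyloxy group ends at C3 and the chain at C4; slow addition and excess 19 are meant to suppress ketene dimerisation, and the new C4 stereocentre forms as a racemate that is erased in step 10.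

Step 9
Reactants: 22 4-[3-(Chr)propyl]-2-(2-methylbut-3-en-2-yl)-3-(triisopropylsilyloxy)cyclobut-2-en-1-one
Product: 24 4-[3-(Chr)propyl]-2-(2-methylbut-3-en-2-yl)cyclobut-2-en-1-one (racemic), via cyclobutenol 23 (not isolated)
Conditions: i-Bu2AlH, CH2Cl2, −78 °C; then 1 M HCl, THF, 0 °C → rt
Reagents that add atoms: none
Why: 1,2-Reduction of the vinylogous silyl ester and acid-induced loss of silanol from the resulting 3-silyloxy allylic alcohol (1,3-carbonyl transposition, as practised on 3-alkoxycyclobutenones) move the carbonyl to the former C3 and leave hydrogen on the former carbonyl carbon; the carbinol stereocentre is lost again, and brief cold dilute acid should spare the aryl silyl ether, prenyl and chromene groups.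

Step 10
Reactants: 24 4-[3-(Chr)propyl]-2-(2-methylbut-3-en-2-yl)cyclobut-2-en-1-one; 25 (ethynyloxy)triisopropylsilane
Product: 29 Kazinol K 4-O-TIPS 8-O-TIPS bis(silyl ether) with free ring A C2–OH, via vinylketene 26 (not isolated), via vinylcyclobutenone 27 (not isolated), via dienylketene 28 (not isolated)
Conditions: 25 (3 equiv), toluene, 80 → 110 °C, sealed tube, argon
Reagents that add atoms: none
Why: Thermal conrotatory 4π opening of 24 breaks the C(=O)–C4 bond with the alkyl chain turning outward and gives (E)-vinylketene 26, whose ketene C=C adds to 25 in a [2+2] cycloaddition (27); a second 4π opening gives dienylketene 28, and 6π electrocyclisation plus tautomerisation gives the phenol, which is a Danheiser benzannulation with a silyl ynol ether. Ring A is closed by a disrotatory 6π electrocyclisation that joins the ketene carbon (C2) to the chain-bearing diene terminus (C1), after C2–C3 and C4–C5 have been made in the [2+2] event. Regiocontrol is needed only in the [2+2]: the nucleophilic CH terminus of 25 attacks the electrophilic ketene carbonyl carbon, so the silyloxy carbon bonds to the carbon bearing the 1,1-dimethylallyl group, which puts C3–H between the oxygens and leaves them differentiated as OH and OTIPS. In the opening of 27 the bulky tertiary alkyl group should rotate outward, which turns the alkenyl group inward as the 6π closure requires. No stereocentre is formed and the one in racemic 24 is erased. Excess 25 is meant to outrun reclosure of 26 and its capture by the phenolic product, while the prenyl, chromene and aryl silyl ether groups are inert at this temperature, the chromene itself being made at a higher one in step 2.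

Step 11
Reactants: 29 Kazinol K 4-O-TIPS 8-O-TIPS bis(silyl ether)
Product: 30 Kazinol K
Conditions: TBAF, AcOH, THF, 0 °C → rt, argon
Reagents that add atoms: none
Why: Fluoride cleaves both aryl silyl ethers in one operation, and the acetic acid buffer keeps the liberated electron-rich phenoxides protonated, so neither acid-induced cyclisation of the o-(1,1-dimethylallyl)phenol nor base-induced oxidation is to be expected.

Compound list
1 | 4,5-dibromobenzene-1,2-diol | Oc1cc(Br)c(Br)cc1O | starting material
2 | 3-chloro-3-methylbut-1-yne | C#CC(C)(C)Cl | starting material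
3 | 4,5-dibromo-2-[(2-methylbut-3-yn-2-yl)oxy]phenol | C#CC(C)(C)Oc1cc(Br)c(Br)cc1O | intermediate
4 | 5,6-dibromo-2,2-dimethyl-2H-chromen-8-ol | Brc1cc(O)c2c(c1Br)C=CC(C)(C)O2 | intermediate
5 | methyl pent-4-enoate | C=CCCC(=O)OC | starting material
6 | methyl 5-(9-borabicyclo[3.3.1]nonan-9-yl)pentanoate | COC(=O)CCCCB1C2CCCC1CCC2 | intermediate
7 | methyl 5-(5-bromo-8-hydroxy-2,2-dimethyl-2H-chromen-6-yl)pentanoate | COC(=O)CCCCc1cc(O)c2c(c1Br)C=CC(C)(C)O2 | intermediate
8 | methyl 5-[5-bromo-2,2-dimethyl-8-(triisopropylsilyloxy)-2H-chromen-6-yl]pentanoate | COC(=O)CCCCc1cc(O[Si](C(C)C)(C(C)C)C(C)C)c2c(c1Br)C=CC(C)(C)O2 | intermediate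
9 | 1-bromo-3-methylbut-2-ene | CC(C)=CCBr | starting material
10 | (3-methylbut-2-en-1-yl)zinc bromide | CC(C)=CC[Zn]Br | intermediate
11 | methyl 5-(Chr)pentanoate | COC(=O)CCCCc1cc(O[Si](C(C)C)(C(C)C)C(C)C)c2c(c1CC=C(C)C)C=CC(C)(C)O2 | intermediate
12 | trimethylstannyl 5-(Chr)pentanoate | C[Sn](C)(C)OC(=O)CCCCc1cc(O[Si](C(C)C)(C(C)C)C(C)C)c2c(c1CC=C(C)C)C=CC(C)(C)O2 | intermediate
13 | 5-(Chr)pentanoic acid | OC(=O)CCCCc1cc(O[Si](C(C)C)(C(C)C)C(C)C)c2c(c1CC=C(C)C)C=CC(C)(C)O2 | intermediate
14 | methyl 2,2-dimethylbut-3-enoate | COC(=O)C(C)(C)C=C | starting material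
15 | dibromomethane | BrCBr | starting material
16 | dibromomethyllithium | [Li]C(Br)Br | intermediate
17 | lithium 1,1-dibromo-3,3-dimethylpenta-1,4-dien-2-olate | [Li+].[O-]C(=C(Br)Br)C(C)(C)C=C | intermediate
18 | lithium 3,3-dimethylpent-4-en-1-yn-1-olate | [Li+].[O-]C#CC(C)(C)C=C | intermediate
19 | [(3,3-dimethylpent-4-en-1-yn-1-yl)oxy]triisopropylsilane | C=CC(C)(C)C#CO[Si](C(C)C)(C(C)C)C(C)C | intermediate
20 | 5-(Chr)pentanoyl chloride | O=C(Cl)CCCCc1cc(O[Si](C(C)C)(C(C)C)C(C)C)c2c(c1CC=C(C)C)C=CC(C)(C)O2 | intermediate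
21 | 5-(Chr)pent-1-en-1-one (alkylketene) | O=C=CCCCc1cc(O[Si](C(C)C)(C(C)C)C(C)C)c2c(c1CC=C(C)C)C=CC(C)(C)O2 | intermediate
22 | 4-[3-(Chr)propyl]-2-(2-methylbut-3-en-2-yl)-3-(triisopropylsilyloxy)cyclobut-2-en-1-one, racemic | O=C1C(C(C)(C)C=C)=C(O[Si](C(C)C)(C(C)C)C(C)C)C1CCCc2cc(O[Si](C(C)C)(C(C)C)C(C)C)c3c(c2CC=C(C)C)C=CC(C)(C)O3 | intermediate
23 | 4-[3-(Chr)propyl]-2-(2-methylbut-3-en-2-yl)-3-(triisopropylsilyloxy)cyclobut-2-en-1-ol, racemic mixture of diastereomers | OC1C(C(C)(C)C=C)=C(O[Si](C(C)C)(C(C)C)C(C)C)C1CCCc2cc(O[Si](C(C)C)(C(C)C)C(C)C)c3c(c2CC=C(C)C)C=CC(C)(C)O3 | intermediate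
24 | 4-[3-(Chr)propyl]-2-(2-methylbut-3-en-2-yl)cyclobut-2-en-1-one, racemic | O=C1C(C(C)(C)C=C)=CC1CCCc2cc(O[Si](C(C)C)(C(C)C)C(C)C)c3c(c2CC=C(C)C)C=CC(C)(C)O3 | intermediate
25 | (ethynyloxy)triisopropylsilane | C#CO[Si](C(C)C)(C(C)C)C(C)C | starting material
26 | (E)-vinylketene: 6-(Chr)-2-(2-methylbut-3-en-2-yl)hexa-1,3-dien-1-one | O=C=C(C(C)(C)C=C)/C=C/CCCc1cc(O[Si](C(C)C)(C(C)C)C(C)C)c2c(c1CC=C(C)C)C=CC(C)(C)O2 | intermediate
27 | 4-[(E)-5-(Chr)pent-1-en-1-yl]-4-(2-methylbut-3-en-2-yl)-3-(triisopropylsilyloxy)cyclobut-2-en-1-one, racemic | O=C1C=C(O[Si](C(C)C)(C(C)C)C(C)C)C1(C(C)(C)C=C)/C=C/CCCc2cc(O[Si](C(C)C)(C(C)C)C(C)C)c3c(c2CC=C(C)C)C=CC(C)(C)O3 | intermediate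
28 | dienylketene: 8-(Chr)-4-(2-methylbut-3-en-2-yl)-3-(triisopropylsilyloxy)octa-1,3,5-trien-1-one, alkenyl group cis to the ketenyl group, C5=C6 E | O=C=C/C(O[Si](C(C)C)(C(C)C)C(C)C)=C(\C=C\CCCc1cc(O[Si](C(C)C)(C(C)C)C(C)C)c2c(c1CC=C(C)C)C=CC(C)(C)O2)C(C)(C)C=C | intermediate
29 | 2-[3-(Chr)propyl]-4-(2-methylbut-3-en-2-yl)-5-(triisopropylsilyloxy)phenol (Kazinol K with ring A C4–OTIPS and chromene C8–OTIPS) | C=CC(C)(C)c1cc(CCCc2cc(O[Si](C(C)C)(C(C)C)C(C)C)c3c(c2CC=C(C)C)C=CC(C)(C)O3)c(O)cc1O[Si](C(C)C)(C(C)C)C(C)C | intermediate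
30 | Kazinol K | C=CC(C)(C)c1cc(CCCc2cc(O)c3c(c2CC=C(C)C)C=CC(C)(C)O3)c(O)cc1O | target

Total step count: 11. Longest linear sequence: 10 steps (steps 1 to 6 and 8 to 11); step 7 is a one-step side branch.

Steps most likely to fail

1. Step 10.
- Risk: the [2+2] event must create a quaternary ring carbon next to the quaternary carbon of the 1,1-dimethylallyl group. It may be slower than reclosure of 26, than capture of 26 by the phenolic product, or than a Cope rearrangement of the crowded 1,5-diene unit in 27.
- Fallback (sets out from 4, comes back at 30): both ring A oxygens end as free hydroxyls, so the two carbon substituents can change roles. The ketene carbon then carries the primary chain and the tertiary alkyl group sits on the diene terminus. The conditions of steps 3 to 5 would be run with methyl but-3-enoate in place of 5. This gives methyl 4-(5-bromo-8-hydroxy-2,2-dimethyl-2H-chromen-6-yl)butanoate F1, its TIPS ether F2 and the prenylated ester F3. The sequence of step 7 applied to F3 would give the chain-bearing siloxyalkyne F4. The slowly dimerising ketene from commercial 3,3-dimethylpent-4-enoyl chloride and Et3N would add to F4 to give the 3-silyloxycyclobutenone F5. Reduction and acid as in step 9 would give the 2-alkyl-4-(1,1-dimethylallyl)cyclobutenone F6. Heating with 25 would give the regioisomeric monosilyl ether F7, and the conditions of step 11 would turn it into 30. The same F7 would also result if the first-formed zwitterion in step 10 closed directly to the six-membered ring, so that deviation would not cost material.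

2. Step 8.
- Risk: dimerisation of the alkylketene, or its consumption by amine-bound acylium species, may outrun cycloaddition to an alkyne whose nucleophilic carbon bears a tertiary alkyl group.
- Fallback (sets out from 11, comes back at 22): the alkylketene is replaced by the more electrophilic and less dimerisation-prone chloro(alkyl)ketene, and chlorine is removed afterwards. The lithium enolate of 11 (LDA, THF, −78 °C) would be chlorinated with N-chlorosuccinimide to the 2-chloro ester F8. Me3SnOH would give the 2-chloro acid F9, and the conditions of step 8 would give the 4-chloro-3-silyloxycyclobutenone F10. Zinc in AcOH/TMEDA/EtOH at 0 °C (the reductive dechlorination used for 4,4-dichlorocyclobutenones) would return 22.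

3. Step 7.
- Risk: addition of the thermally fragile dibromomethyllithium to a neopentyl-type ester may be too slow at −78 °C, so the carbenoid decomposes before the carbonyl is attacked.
- Fallback (sets out from 14, comes back at 19): the same ynolate is reached by oxidation of an acetylide instead of by carbenoid rearrangement. i-Bu2AlH at −78 °C would reduce 14 to 2,2-dimethylbut-3-enal F11. Seyferth–Gilbert homologation with dimethyl (1-diazo-2-oxopropyl)phosphonate and K2CO3 in MeOH would give 3,3-dimethylpent-4-en-1-yne F12. Lithiation with n-BuLi, oxidation with t-BuOOLi to ynolate 18 and silylation with TIPSOTf would give 19.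

Further compounds
F1 | step 10 | methyl 4-(5-bromo-8-hydroxy-2,2-dimethyl-2H-chromen-6-yl)butanoate | COC(=O)CCCc1cc(O)c2c(c1Br)C=CC(C)(C)O2
F2 | step 10 | methyl 4-[5-bromo-2,2-dimethyl-8-(triisopropylsilyloxy)-2H-chromen-6-yl]butanoate | COC(=O)CCCc1cc(O[Si](C(C)C)(C(C)C)C(C)C)c2c(c1Br)C=CC(C)(C)O2
F3 | step 10 | methyl 4-(Chr)butanoate | COC(=O)CCCc1cc(O[Si](C(C)C)(C(C)C)C(C)C)c2c(c1CC=C(C)C)C=CC(C)(C)O2
F4 | step 10 | {[5-(Chr)pent-1-yn-1-yl]oxy}triisopropylsilane | CC(C)[Si](OC#CCCCc1cc(O[Si](C(C)C)(C(C)C)C(C)C)c2c(c1CC=C(C)C)C=CC(C)(C)O2)(C(C)C)C(C)C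
F5 | step 10 | 2-[3-(Chr)propyl]-4-(2-methylbut-3-en-2-yl)-3-(triisopropylsilyloxy)cyclobut-2-en-1-one, racemic | O=C1C(CCCc2cc(O[Si](C(C)C)(C(C)C)C(C)C)c3c(c2CC=C(C)C)C=CC(C)(C)O3)=C(O[Si](C(C)C)(C(C)C)C(C)C)C1C(C)(C)C=C
F6 | step 10 | 2-[3-(Chr)propyl]-4-(2-methylbut-3-en-2-yl)cyclobut-2-en-1-one, racemic | O=C1C(CCCc2cc(O[Si](C(C)C)(C(C)C)C(C)C)c3c(c2CC=C(C)C)C=CC(C)(C)O3)=CC1C(C)(C)C=C
F7 | step 10 | 4-[3-(Chr)propyl]-2-(2-methylbut-3-en-2-yl)-5-(triisopropylsilyloxy)phenol | C=CC(C)(C)c1cc(CCCc2cc(O[Si](C(C)C)(C(C)C)C(C)C)c3c(c2CC=C(C)C)C=CC(C)(C)O3)c(O[Si](C(C)C)(C(C)C)C(C)C)cc1O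
F8 | step 8 | methyl 2-chloro-5-(Chr)pentanoate, racemic | COC(=O)C(Cl)CCCc1cc(O[Si](C(C)C)(C(C)C)C(C)C)c2c(c1CC=C(C)C)C=CC(C)(C)O2
F9 | step 8 | 2-chloro-5-(Chr)pentanoic acid, racemic | OC(=O)C(Cl)CCCc1cc(O[Si](C(C)C)(C(C)C)C(C)C)c2c(c1CC=C(C)C)C=CC(C)(C)O2
F10 | step 8 | 4-chloro-4-[3-(Chr)propyl]-2-(2-methylbut-3-en-2-yl)-3-(triisopropylsilyloxy)cyclobut-2-en-1-one, racemic | O=C1C(C(C)(C)C=C)=C(O[Si](C(C)C)(C(C)C)C(C)C)C1(Cl)CCCc2cc(O[Si](C(C)C)(C(C)C)C(C)C)c3c(c2CC=C(C)C)C=CC(C)(C)O3
F11 | step 7 | 2,2-dimethylbut-3-enal | C=CC(C)(C)C=O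
F12 | step 7 | 3,3-dimethylpent-4-en-1-yne | C=CC(C)(C)C#C
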